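**Assumption:** commercial (2S)-hesperetin (the aglycone of natural hesperidin) is bought as the single enantiomer and its ee is checked by chiral HPLC before use. The route has not been run; selectivities are argued from mechanism and analogy.

## Retrosynthetic overview

1. Target ⇐ its 7-O-MOM ether (acidic deprotection, last step).
2. 7-O-MOM ether ⇐ a 5-O-prenyl, 4'-O-(1,1-dimethylpropargyl) ether in one pot: para-Claisen–Cope (O5→C6→C8) places the 8-prenyl group, and propargyl Claisen/[1,5]-H/oxa-6π electrocyclisation closes the pyran, the only ring that is built.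
3. Propargyl ether ⇐ 2'-prenyl catechol (4'-O alkylation; the 3'-OH is shielded by the 2'-prenyl group) ⇐ 2'-prenyl guaiacol (IBX oxidative demethylation).
4. 2'-Prenyl guaiacol ⇐ 3'-O-(1,1-dimethylallyl) ether by aromatic Claisen (O3'→C2'); its precursors come from 7-O-MOM-hesperetin by Pd reverse prenylation (O3') and Mitsunobu prenylation (O5).
5. Rings A, B, C and the C2 stereocentre are bought in (2S)-hesperetin, whose 3'-OH/4'-OMe pattern tells the two B-ring oxygens apart.

## Route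

**Step 1**
Reactants: 1 (2S)-hesperetin
Product: 2 (2S)-5-hydroxy-2-(3-hydroxy-4-methoxyphenyl)-7-(methoxymethoxy)chroman-4-one
Conditions: MOMCl (1.05 equiv), K2CO3 (1.1 equiv), acetone, 0 °C → rt
Reagents that add atoms: chloromethyl methyl ether (MOMCl), COCCl
Why: Williamson-type O-alkylation in which one equivalent of weak base ionises only the vinylogous-acid 7-OH (pKa about 7.5, against about 10 for 3'-OH and a chelated 5-OH), and with O4' methylated the C2 centre has no easy ring-opening path under these mild conditions.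

**Step 2**
Reactants: 2 (2S)-5-hydroxy-2-(3-hydroxy-4-methoxyphenyl)-7-(methoxymethoxy)chroman-4-one; 3 tert-butyl 2-methylbut-3-en-2-yl carbonate
Product: 4 (2S)-5-hydroxy-2-[4-methoxy-3-(2-methylbut-3-en-2-yloxy)phenyl]-7-(methoxymethoxy)chroman-4-one
Conditions: Pd(PPh3)4 (3 mol %), THF, 0 °C → rt
Reagents that add atoms: none
Why: Tsuji–Trost O-allylation (decarboxylative reverse prenylation) in which the 3'-phenoxide attacks the more substituted end of the π-(1,1-dimethylallyl)palladium cation to give the tertiary ether under neutral conditions, while the hydrogen-bonded 5-OH stays free.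

**Step 3**
Reactants: 4 (2S)-5-hydroxy-2-[4-methoxy-3-(2-methylbut-3-en-2-yloxy)phenyl]-7-(methoxymethoxy)chroman-4-one; 5 3-methylbut-2-en-1-ol (prenol)
Product: 6 (2S)-2-[4-methoxy-3-(2-methylbut-3-en-2-yloxy)phenyl]-7-(methoxymethoxy)-5-(3-methylbut-2-enyloxy)chroman-4-one
Conditions: PPh3, DIAD, THF, 0 °C → rt
Reagents that add atoms: none
Why: Mitsunobu etherification of the only phenol left, the chelated 5-OH, by the activated primary allylic alcohol under essentially neutral conditions that do not touch C2.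

**Step 4**
Reactants: 6 (2S)-2-[4-methoxy-3-(2-methylbut-3-en-2-yloxy)phenyl]-7-(methoxymethoxy)-5-(3-methylbut-2-enyloxy)chroman-4-one
Product: 8 (2S)-2-[3-hydroxy-4-methoxy-2-(3-methylbut-2-enyl)phenyl]-7-(methoxymethoxy)-5-(3-methylbut-2-enyloxy)chroman-4-one, via C2' cyclohexadienone 7 (not isolated)
Conditions: PhMe, 115 °C, sealed tube, Ar
Reagents that add atoms: none
Why: Aromatic Claisen [3,3]-sigmatropic rearrangement of the tertiary allyl aryl ether to C2', the only ortho position carrying hydrogen (C4' bears OMe), followed by enolisation to the linear prenyl phenol, while the primary 5-O-prenyl ether needs Eu(III) or roughly 190 °C and stays in place.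

**Step 5**
Reactants: 8 (2S)-2-[3-hydroxy-4-methoxy-2-(3-methylbut-2-enyl)phenyl]-7-(methoxymethoxy)-5-(3-methylbut-2-enyloxy)chroman-4-one
Product: 10 (2S)-2-[3,4-dihydroxy-2-(3-methylbut-2-enyl)phenyl]-7-(methoxymethoxy)-5-(3-methylbut-2-enyloxy)chroman-4-one, via o-quinone 9 (not isolated)
Conditions: IBX (1.2 equiv), DMF, 0 °C → rt; then aq. Na2S2O4
Reagents that add atoms: 2-iodoxybenzoic acid (IBX), O=C1OI(=O)(O)c2ccccc12
Why: IBX oxidative demethylation in which the iodane bound to the only phenol (3'-OH) delivers oxygen to the methoxy-bearing ortho carbon, methanol is lost to give the o-quinone, and dithionite reduces it at once to the catechol before it can tautomerise toward C2–H or the prenyl CH2.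

**Step 6**
Reactants: 10 (2S)-2-[3,4-dihydroxy-2-(3-methylbut-2-enyl)phenyl]-7-(methoxymethoxy)-5-(3-methylbut-2-enyloxy)chroman-4-one; 11 3-chloro-3-methylbut-1-yne
Product: 12 (2S)-2-[3-hydroxy-2-(3-methylbut-2-enyl)-4-(2-methylbut-3-yn-2-yloxy)phenyl]-7-(methoxymethoxy)-5-(3-methylbut-2-enyloxy)chroman-4-one
Conditions: CuCl2·2H2O (1 mol %), DBU (1.2 equiv), degassed MeCN, −5 → 0 °C
Reagents that add atoms: none
Why: Copper-catalysed propargylic etherification (SN1-type, via a copper acetylide/allenylidene) in which the bulky tertiary electrophile takes the 4'-phenoxide, flanked only by OH and H, rather than the 3'-OH wedged between the 2'-prenyl group and O4', and the short exposure to DBU at 0 °C limits epimerisation at C2.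

**Step 7**
Reactants: 12 (2S)-2-[3-hydroxy-2-(3-methylbut-2-enyl)-4-(2-methylbut-3-yn-2-yloxy)phenyl]-7-(methoxymethoxy)-5-(3-methylbut-2-enyloxy)chroman-4-one
Product: 16 (2S)-5-hydroxy-2-[8-hydroxy-2,2-dimethyl-7-(3-methylbut-2-enyl)-2H-chromen-6-yl]-7-(methoxymethoxy)-8-(3-methylbut-2-enyl)chroman-4-one, via C6 cyclohexadienone 13 (not isolated), via 8-prenyl propargyl ether 14 (not isolated), via o-quinone methide 15 (not isolated)
Conditions: Eu(fod)3 (10 mol %), PhMe, 70 °C; then 115 °C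
Reagents that add atoms: none
Why: Two pericyclic cascades in one pot: Eu(III) chelated between C4=O and O5 triggers Claisen [3,3] to C6, Cope [3,3] to C8 and enolisation (para-Claisen–Cope) to put the prenyl group on C8, then at 115 °C the aryl propargyl ether undergoes Claisen [3,3] to C5' (its only free ortho position), enolisation, [1,5]-H shift and oxa-6π electrocyclisation to close the 2,2-dimethyl-2H-pyran, all without touching C2.

**Step 8**
Reactants: 16 (2S)-5-hydroxy-2-[8-hydroxy-2,2-dimethyl-7-(3-methylbut-2-enyl)-2H-chromen-6-yl]-7-(methoxymethoxy)-8-(3-methylbut-2-enyl)chroman-4-one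
Product: 17 (2S)-5,7-dihydroxy-2-[8-hydroxy-2,2-dimethyl-7-(3-methylbut-2-enyl)-2H-chromen-6-yl]-8-(3-methylbut-2-enyl)chroman-4-one
Conditions: 3 M aq. HCl, MeOH, 40 °C, stopped at full conversion
Reagents that add atoms: none
Why: Acid-catalysed acetal solvolysis of the 7-O-MOM ether on the electron-poor ring, under mild conditions where flavanones are configurationally stable and the prenyl and chromene alkenes survive.

## Compound list

1 | (2S)-hesperetin, (2S)-5,7-dihydroxy-2-(3-hydroxy-4-methoxyphenyl)chroman-4-one | COc1ccc(cc1O)[C@@H]1CC(=O)c2c(O)cc(O)cc2O1 | starting material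
2 | (2S)-5-hydroxy-2-(3-hydroxy-4-methoxyphenyl)-7-(methoxymethoxy)chroman-4-one | COc1ccc(cc1O)[C@@H]1CC(=O)c2c(O)cc(OCOC)cc2O1 | intermediate
3 | tert-butyl 2-methylbut-3-en-2-yl carbonate | CC(C)(C)OC(=O)OC(C)(C)C=C | starting material
4 | (2S)-5-hydroxy-2-[4-methoxy-3-(2-methylbut-3-en-2-yloxy)phenyl]-7-(methoxymethoxy)chroman-4-one | COc1ccc(cc1OC(C)(C)C=C)[C@@H]1CC(=O)c2c(O)cc(OCOC)cc2O1 | intermediate
5 | 3-methylbut-2-en-1-ol (prenol) | CC(C)=CCO | starting material
6 | (2S)-2-[4-methoxy-3-(2-methylbut-3-en-2-yloxy)phenyl]-7-(methoxymethoxy)-5-(3-methylbut-2-enyloxy)chroman-4-one | COc1ccc(cc1OC(C)(C)C=C)[C@@H]1CC(=O)c2c(OCC=C(C)C)cc(OCOC)cc2O1 | intermediate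
7 | (2S)-2-[4-methoxy-6-(3-methylbut-2-enyl)-5-oxocyclohexa-1,3-dienyl]-7-(methoxymethoxy)-5-(3-methylbut-2-enyloxy)chroman-4-one, Claisen dienone, both C2' epimers | COC1=CC=C(C(CC=C(C)C)C1=O)[C@@H]1CC(=O)c2c(OCC=C(C)C)cc(OCOC)cc2O1 | intermediate (not isolated)
8 | (2S)-2-[3-hydroxy-4-methoxy-2-(3-methylbut-2-enyl)phenyl]-7-(methoxymethoxy)-5-(3-methylbut-2-enyloxy)chroman-4-one | CC(C)=CCc1c(ccc(OC)c1O)[C@@H]1CC(=O)c2c(OCC=C(C)C)cc(OCOC)cc2O1 | intermediate
9 | (2S)-7-(methoxymethoxy)-2-[2-(3-methylbut-2-enyl)-3,4-dioxocyclohexa-1,5-dienyl]-5-(3-methylbut-2-enyloxy)chroman-4-one | CC(C)=CCC1=C(C=CC(=O)C1=O)[C@@H]1CC(=O)c2c(OCC=C(C)C)cc(OCOC)cc2O1 | intermediate (not isolated)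
10 | (2S)-2-[3,4-dihydroxy-2-(3-methylbut-2-enyl)phenyl]-7-(methoxymethoxy)-5-(3-methylbut-2-enyloxy)chroman-4-one | CC(C)=CCc1c(ccc(O)c1O)[C@@H]1CC(=O)c2c(OCC=C(C)C)cc(OCOC)cc2O1 | intermediate
11 | 3-chloro-3-methylbut-1-yne | CC(C)(Cl)C#C | starting material
12 | (2S)-2-[3-hydroxy-2-(3-methylbut-2-enyl)-4-(2-methylbut-3-yn-2-yloxy)phenyl]-7-(methoxymethoxy)-5-(3-methylbut-2-enyloxy)chroman-4-one | CC(C)=CCc1c(ccc(OC(C)(C)C#C)c1O)[C@@H]1CC(=O)c2c(OCC=C(C)C)cc(OCOC)cc2O1 | intermediate
13 | (2S)-2-[3-hydroxy-2-(3-methylbut-2-enyl)-4-(2-methylbut-3-yn-2-yloxy)phenyl]-6-(2-methylbut-3-en-2-yl)-7-(methoxymethoxy)-2,3-dihydro-4H-chromene-4,5(6H)-dione, both C6 epimers | CC(C)=CCc1c(ccc(OC(C)(C)C#C)c1O)[C@@H]1CC(=O)C2=C(C=C(OCOC)C(C(C)(C)C=C)C2=O)O1 | intermediate (not isolated)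
14 | (2S)-5-hydroxy-2-[3-hydroxy-2-(3-methylbut-2-enyl)-4-(2-methylbut-3-yn-2-yloxy)phenyl]-7-(methoxymethoxy)-8-(3-methylbut-2-enyl)chroman-4-one | CC(C)=CCc1c(ccc(OC(C)(C)C#C)c1O)[C@@H]1CC(=O)c2c(O)cc(OCOC)c(CC=C(C)C)c2O1 | intermediate (not isolated)
15 | (2S)-5-hydroxy-2-[5-hydroxy-6-(3-methylbut-2-enyl)-3-(3-methylbut-2-enylidene)-4-oxocyclohexa-1,5-dienyl]-7-(methoxymethoxy)-8-(3-methylbut-2-enyl)chroman-4-one, Z-alkylidene needed for ring closure | CC(C)=CCC1=C(O)C(=O)C(=CC=C(C)C)C=C1[C@@H]1CC(=O)c2c(O)cc(OCOC)c(CC=C(C)C)c2O1 | intermediate (not isolated)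
16 | (2S)-5-hydroxy-2-[8-hydroxy-2,2-dimethyl-7-(3-methylbut-2-enyl)-2H-chromen-6-yl]-7-(methoxymethoxy)-8-(3-methylbut-2-enyl)chroman-4-one | CC(C)=CCc1c([C@@H]2CC(=O)c3c(O)cc(OCOC)c(CC=C(C)C)c3O2)cc2c(c1O)OC(C)(C)C=C2 | intermediate
17 | (2S)-5,7-dihydroxy-2-[8-hydroxy-2,2-dimethyl-7-(3-methylbut-2-enyl)-2H-chromen-6-yl]-8-(3-methylbut-2-enyl)chroman-4-one (CNP0328260.1) | CC(C)=CCc1c([C@@H]2CC(=O)c3c(O)cc(O)c(CC=C(C)C)c3O2)cc2c(c1O)OC(C)(C)C=C2 | target

## Step count and risks

Total step count: 8. Longest linear sequence: 8 (1 → 17); compounds 3, 5 and 11 are bought. The ee should be re-checked at 10, 12 and 17, because steps 5 and 6 are the only places where C2 could erode.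

**Step 5, oxidative demethylation beside the 2'-prenyl group.** Oxygen transfer might instead go to the prenyl-bearing C2' and give an o-quinol, or the o-quinone might tautomerise before it is reduced. The fallback sets out from 2 and comes back to the route at 16. The demethylation is moved to the start, where the guaiacol has a free C–H on its other side and no prenyl group. IBX in DMF followed by Na2S2O4 turns 2 into (2S)-7-O-MOM-eriodictyol F1. Mono-alkylation with 11 (CuCl2/DBU, MeCN, 0 °C) gives the 4'-O-(1,1-dimethylpropargyl) ether F2, which has to be separated from its 3'-O isomer because there is no steric bias here; about half the material is lost. Heating in PhMe at 115 °C gives the linear chromenol F3. Carbonate 3 with Pd(PPh3)4 gives the 3'-O-(1,1-dimethylallyl) ether F4, and Mitsunobu reaction with 5 gives the 5-O-prenyl ether F5. One Eu(fod)3 operation in PhMe at 70 then 115 °C shifts both allyl groups (O5→C8 by Claisen–Cope, O3'→C2' by Claisen) and delivers 16.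

**Step 6, site-selective tertiary propargylation of the catechol.** The 3'-O ether may compete, the catechol may be oxidised by copper, or the hindered alkylation may stall. The fallback sets out from 10 and comes back at 16. The pyran is built from carbon instead of oxygen: 10 with 3-methylbut-2-enal (CC(C)=CC=O) and ethylenediammonium diacetate (20 mol %) in PhMe at 100 °C. The aldol-type attack can lead to a chromene only through C5', the sole free position ortho to a phenol. Dehydration to the o-quinone methide and oxa-6π closure give the 5-O-prenyl chromene F6. This annulation has little precedent on catechols, but its regiochemistry is fixed by the substitution pattern. Eu(fod)3 in PhMe at 70 °C then performs the para-Claisen–Cope and gives 16.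

**Step 7, two cascades in one pot.** The Claisen may stop at the C6-(1,1-dimethylallyl) phenol instead of going on to C8, or Eu(III) may be sequestered by the catechol mono-ether. The fallback sets out from 8 and comes back at 14. The ring-A rearrangement is done alone and early: Eu(fod)3 in CHCl3 at 65 °C converts 8 into the 8-prenyl guaiacol F7, from which a C6 isomer can be removed at a cheap stage. IBX then Na2S2O4 gives the 8-prenyl catechol F8. Propargylation with 11 as in step 6 gives 14, now isolated, and plain heating in PhMe at 115 °C closes the pyran to 16.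

## Further compounds

F1 | step 5 | (2S)-2-(3,4-dihydroxyphenyl)-5-hydroxy-7-(methoxymethoxy)chroman-4-one (7-O-MOM-eriodictyol) | Oc1ccc(cc1O)[C@@H]1CC(=O)c2c(O)cc(OCOC)cc2O1
F2 | step 5 | (2S)-5-hydroxy-2-[3-hydroxy-4-(2-methylbut-3-yn-2-yloxy)phenyl]-7-(methoxymethoxy)chroman-4-one | C#CC(C)(C)Oc1ccc(cc1O)[C@@H]1CC(=O)c2c(O)cc(OCOC)cc2O1
F3 | step 5 | (2S)-5-hydroxy-2-(8-hydroxy-2,2-dimethyl-2H-chromen-6-yl)-7-(methoxymethoxy)chroman-4-one | CC1(C)C=Cc2cc(cc(O)c2O1)[C@@H]1CC(=O)c2c(O)cc(OCOC)cc2O1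
F4 | step 5 | (2S)-2-[2,2-dimethyl-8-(2-methylbut-3-en-2-yloxy)-2H-chromen-6-yl]-5-hydroxy-7-(methoxymethoxy)chroman-4-one | CC1(C)C=Cc2cc(cc(OC(C)(C)C=C)c2O1)[C@@H]1CC(=O)c2c(O)cc(OCOC)cc2O1
F5 | step 5 | (2S)-2-[2,2-dimethyl-8-(2-methylbut-3-en-2-yloxy)-2H-chromen-6-yl]-7-(methoxymethoxy)-5-(3-methylbut-2-enyloxy)chroman-4-one | CC1(C)C=Cc2cc(cc(OC(C)(C)C=C)c2O1)[C@@H]1CC(=O)c2c(OCC=C(C)C)cc(OCOC)cc2O1
F6 | step 6 | (2S)-2-[8-hydroxy-2,2-dimethyl-7-(3-methylbut-2-enyl)-2H-chromen-6-yl]-7-(methoxymethoxy)-5-(3-methylbut-2-enyloxy)chroman-4-one | CC(C)=CCc1c([C@@H]2CC(=O)c3c(OCC=C(C)C)cc(OCOC)cc3O2)cc2c(c1O)OC(C)(C)C=C2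
F7 | step 7 | (2S)-5-hydroxy-2-[3-hydroxy-4-methoxy-2-(3-methylbut-2-enyl)phenyl]-7-(methoxymethoxy)-8-(3-methylbut-2-enyl)chroman-4-one | CC(C)=CCc1c(ccc(OC)c1O)[C@@H]1CC(=O)c2c(O)cc(OCOC)c(CC=C(C)C)c2O1
F8 | step 7 | (2S)-2-[3,4-dihydroxy-2-(3-methylbut-2-enyl)phenyl]-5-hydroxy-7-(methoxymethoxy)-8-(3-methylbut-2-enyl)chroman-4-one | CC(C)=CCc1c(ccc(O)c1O)[C@@H]1CC(=O)c2c(O)cc(OCOC)c(CC=C(C)C)c2O1
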